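## Structural features

The target is a B-type proanthocyanidin trimer of three flavan-3-ol units. Each unit is a chroman (ring A fused to the oxygen heterocycle, ring C) with a catechol ring B at C2. The upper and middle units are (−)-epicatechin esterified at O3 with gallic acid; the lower unit is (+)-catechin with a free 3-hydroxyl. Two aryl–C(sp3) bonds join the units: C4 of the upper unit to C8 of the middle unit, and C4 of the middle unit to C6 of the lower unit. There are eight stereocentres: a contiguous C2–C3–C4 triad in each of the upper and middle rings C (2,3-cis, 3,4-trans, so both C4 aryl groups are β) and the 2,3-trans pair (2R,3S) of the lower unit. The interflavan bonds ionise in acid, the eighteen phenolic hydroxyls oxidise easily and, when free, allow base to open ring C and epimerise C2, and the gallates are base-labile esters. The real difficulty is to make two different interflavan bonds (one to C8, one to C6), each 4β, without oligomerisation, and to finish with two of the three secondary hydroxyls acylated. The key step uses the fact that C4 of the upper unit is a diarylmethine between C4a of a phloroglucinol ring A with no other carbon substituent and C8 of the middle unit, and is β to C2, which can be an aldehyde carbon. Ring C of the upper unit can therefore be annulated onto a propenal chain at C8 of the middle unit by forming C4–C4a and O1–C2.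

## Logic of the disconnections

30 from 29: eighteen benzyl C–O bonds and the C8–Br bond of the lower unit are cut. All phenols stay masked until the end and the bromine that directed the last coupling leaves in the same operation. The forward step must be neutral and must not let HBr build up.

29 from 25 and 28: the bond C4(middle)–C6(lower) is cut. This splits the trimer into a dimer and a monomer; the 4-alkoxy group of 25 is a latent C4 cation and the bromine of 28 leaves C6 as its only nucleophilic ring A carbon. The forward step must ionise C4 of 25 at low temperature without breaking the existing interflavan bond, and attack must come from the β face.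

28 from 27 from 26: a C–Br bond and four benzyl C–O bonds are cut. The lower unit comes from the chiral pool with C2 and C3 set and its 3-hydroxyl left free.

25 from 23 and 24; 23 from 22: two ester C–O bonds and one Si–O bond are cut. Both gallates are introduced together, after the last organometallic step, so only a silyl ether has to survive the strong nucleophiles used earlier. The forward acylation must succeed on two hindered secondary alcohols.

22 from 21, 21 from 20, 20 from 17 and 19 (19 from 18): O1–C2 of the upper ring C, then the C2–H bond, then the bond from C2 to ring B are cut. Ring B enters as an aryl nucleophile on a lactone carbonyl, the C2 carbinol is set from the adjacent C3 hydroxyl by chelation, and ring closure inverts C2. The forward sequence must give the 1,2-anti diol and a clean SN2 closure so that C2 and C3 end up cis.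

17 from 15, 15 from 14: the C3–O bond is cut and the oxidation level at C2 is adjusted. The C3 oxygen is placed anti to the C4 aryl group on a lactone enolate, which fixes the 3,4-trans relation. The forward hydroxylation must run at low temperature on an aryl ester enolate.

14 from 8 and 12 through 13: C4–C4a and O1–C2 of the upper unit are cut. This removes ring A and ring C of the upper unit in one operation and leaves an enal and a symmetric phenol; one stereocentre (C4) must be set by the catalyst. The forward step must favour ortho-carbon attack and must tolerate the acid-labile 4-alkoxy group of 8.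

8 from 7, 7 from 5 through 6, 5 from 4, 4 from 3, 3 from 2, 2 from 1: the C=C bond of the enal, the C8–CHO bond, the C8–Br bond, the Si–O bond, the C4–O bond and four benzyl C–O bonds are cut. The middle unit comes from the chiral pool; its C4 leaving group is installed early, before C8 is functionalised, and must then survive every later step up to 20.

12 from 11, 11 from 10, 10 from 9: one acetyl C–O bond and two benzyl C–O bonds are cut. The triacetate lets exactly two benzyl groups be placed on a symmetric triphenol without C-alkylation.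

## Other disconnections considered

Alternative 1: The middle ring C is cut at O1–C2 and C3–C4 (retro hetero-Diels–Alder). In the forward step the benzhydrol A2, whose carbinol carbon already carries C6 of a benzylated 8-bromocatechin, is ionised to an ortho-quinone methide that adds the (Z)-enol gallate A3 to give A1. The upper unit would then be attached at C8 of A1 with the 4-activated gallate donor A4.
- In favour: the cycloaddition is convergent, brings the gallate in with the dienophile, and transfers the Z geometry suprafacially to the 2,3-cis relation. The C4–C6 bond is made beforehand by carbonyl addition, so the 6-position is fixed by construction. On step economy to the lower dimer and on securing the 4→6 position this alternative is better than the chosen plan.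
- Against: the absolute sense and the 3,4-trans relation depend only on the remote stereocentres of the catechin part. The required orientation (O1 to the aryl-bearing carbon) sets the styrene polarisation against that of the enol ester. A3 must be made and kept as the Z isomer.
- Comparison: the later union of A4 with A1 is a cationic coupling with the same self-condensation risk as step 20 of the chosen plan, so the two are equal there. Mechanistically the alternative sets three centres in one concerted step without reagent control, whereas the chosen plan sets each centre separately under catalyst, enolate-face or chelate control.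

Alternative 2: The lower ring C is cut at C2=C3 of its 4H-chromene form. In the forward step low-valent titanium from TiCl3 and Zn couples the aldehyde carbon and the aryl ester carbonyl carbon of A6 (McMurry-type oxo-ester coupling) to give A5.
- In favour: the conditions are non-acidic and the closure to cyclic enol ethers is an established reaction type. The lower ring A enters as a symmetric arene, so no 6-versus-8 question arises when the middle–lower bond is made; on that point the alternative is better than step 20 of the chosen plan. Hydroboration–oxidation of A5 would add H and OH syn and give the 2,3-trans relation that catechin needs.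
- Against: the absolute configuration at C2 and C3 would need a chiral borane, because the nearest stereocentre lies across a biaryl-type bond. Low-valent titanium may also attack the aryl bromide. The enol ether of A5 is acid-labile, which conflicts with the later cationic attachment of the upper unit.
- Comparison: the sequence rebuilds a unit that 26 supplies enantiopure in two steps. The chosen plan also rebuilds a chiral-pool unit (the upper epicatechin), so the two are equal in principle, but the chosen plan gains control of the 4→8 bond from it, whereas here step economy is worse.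

Alternative 3: The lower ring C is cut at C4–C4a. In the forward step the ring A carbon ortho to the ether oxygen of A8 opens the terminal epoxide carbon (6-endo, acid-promoted Friedel–Crafts epoxide–arene cyclisation) to give A7.
- In favour: C2 and C3 are set in an acyclic precursor by dependable asymmetric epoxidation chemistry and are not touched in the closure. Only one ring A carbon is free. The 3-hydroxyl emerges unprotected and already distinguished from the two hydroxyls to be galloylated; here the alternative is the equal of the chosen plan, which carries the same free hydroxyl in 28.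
- Against: the closure needs a Lewis or Brønsted acid while the acid-labile middle–lower bond is present. The benzylic aryl ether at C2, next to an electron-rich ring B, can ionise and scramble C2. The hindered aryl ether A8 is hard to assemble.
- Comparison: the chosen key step runs under weakly acidic amine catalysis with no cationic intermediate, which is safer mechanistically. In step count the alternative is longer, because it replaces two steps from 26.

Key step: step 10

Assumption: 18 and 24 are bought as such; 28 is used with its 3-hydroxyl free because the coupling of step 20 alkylates carbon, not oxygen.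

## Route

Step 1
Reactants: 1 (−)-epicatechin
Product: 2 5,7,3',4'-tetra-O-benzyl-(−)-epicatechin
Conditions: BnBr (4.4 equiv), K2CO3, DMF, 0 °C to rt, Ar
Reagents that add atoms: benzyl bromide, BrCc1ccccc1
Why: Williamson etherification of the four phenols; K2CO3 does not deprotonate the secondary 3-hydroxyl, and low temperature with exclusion of air limits base-induced epimerisation at C2.

Step 2
Reactants: 2 5,7,3',4'-tetra-O-benzyl-(−)-epicatechin
Product: 3 (2R,3R,4S)-5,7,3',4'-tetra-O-benzyl-4-(2-ethoxyethoxy)flavan-3-ol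
Conditions: DDQ (2 equiv), 2-ethoxyethanol (5 equiv), CH2Cl2, rt
Reagents that add atoms: 2-ethoxyethanol, CCOCCO
Why: Oxidative benzylic etherification: DDQ abstracts hydride from C4, which is activated by the ortho and para oxygens of ring A, and the alcohol captures the cation on the β face, anti to the axial 3-hydroxyl, to give the 4β ether.

Step 3
Reactants: 3 (2R,3R,4S)-5,7,3',4'-tetra-O-benzyl-4-(2-ethoxyethoxy)flavan-3-ol
Product: 4 3-O-tert-butyldimethylsilyl ether of 3
Conditions: TBSCl, imidazole, DMF, rt to 40 °C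
Reagents that add atoms: tert-butyldimethylsilyl chloride, CC(C)(C)[Si](C)(C)Cl
Why: Silylation under non-acidic conditions leaves the benzylic 4-ether intact; the silyl ether removes the only acidic proton before lithiation and should survive every step up to 16.

Step 4
Reactants: 4 3-O-tert-butyldimethylsilyl ether of 3
Product: 5 8-bromo derivative of 4
Conditions: NBS (1.05 equiv), CH2Cl2, −78 to 0 °C
Reagents that add atoms: N-bromosuccinimide, O=C1CCC(=O)N1Br
Why: Electrophilic aromatic bromination of the phloroglucinol-type ring A, which is much more electron-rich than ring B; C8 (between O1 and the 7-benzyloxy group) is the known site for benzylated flavan-3-ols, and low temperature keeps traces of HBr from ionising C4.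

Step 5
Reactants: 5 8-bromo derivative of 4
Product: 7 8-formyl derivative of 4, via 8-lithio arene 6 (not isolated)
Conditions: n-BuLi, THF, −78 °C; DMF, −78 to 0 °C; aq. NH4Cl
Reagents that add atoms: N,N-dimethylformamide, CN(C)C=O
Why: Bromine–lithium exchange is faster at −78 °C than attack on any ether or silyl group, and formylation of the aryllithium with DMF (Bouveault aldehyde synthesis) gives the aldehyde on work-up.

Step 6
Reactants: 7 8-formyl derivative of 4
Product: 8 (E)-3-[(2R,3R,4S)-5,7-bis(benzyloxy)-2-(3,4-bis(benzyloxy)phenyl)-3-(tert-butyldimethylsilyloxy)-4-(2-ethoxyethoxy)chroman-8-yl]propenal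
Conditions: Ph3P=CHCHO (1.3 equiv), toluene, 90 °C
Reagents that add atoms: (triphenylphosphoranylidene)acetaldehyde, O=CC=P(c1ccccc1)(c1ccccc1)c1ccccc1
Why: Wittig olefination with a stabilised ylide gives the (E)-enal; the aldehyde cannot enolise, and a small excess of ylide with monitoring limits a second homologation.

Step 7
Reactants: 9 phloroglucinol
Product: 10 benzene-1,3,5-triyl triacetate
Conditions: Ac2O, pyridine, rt
Reagents that add atoms: acetic anhydride, CC(=O)OC(C)=O
Why: Exhaustive O-acetylation of a triphenol; the triacetate masks the strongly C-nucleophilic phloroglucinol nucleus for the next step.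

Step 8
Reactants: 10 benzene-1,3,5-triyl triacetate
Product: 11 3,5-bis(benzyloxy)phenyl acetate
Conditions: NaH (4 equiv), BnCl (2.1 equiv), H2O (2 equiv), DMF, 0 °C
Reagents that add atoms: benzyl chloride, ClCc1ccccc1
Why: Hydroxide formed in situ cleaves the acetates one at a time and each phenoxide is O-benzylated as it forms (Williamson etherification); the low standing concentration of phenoxide suppresses C-benzylation and the stoichiometry leaves the third acetate.

Step 9
Reactants: 11 3,5-bis(benzyloxy)phenyl acetate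
Product: 12 3,5-bis(benzyloxy)phenol
Conditions: K2CO3 (0.2 equiv), MeOH, rt
Reagents that add atoms: none
Why: Base-catalysed transesterification of an aryl acetate with methanol; benzyl ethers are inert.

Step 10
Reactants: 8 (E)-enal of the middle unit; 12 3,5-bis(benzyloxy)phenol (1.5 equiv)
Product: 14 (4R)-5,7-bis(benzyloxy)-4-[(2R,3R,4S)-5,7-bis(benzyloxy)-2-(3,4-bis(benzyloxy)phenyl)-3-(tert-butyldimethylsilyloxy)-4-(2-ethoxyethoxy)chroman-8-yl]chroman-2-ol (lactol epimers), via ring-open hydroxy aldehyde 13 (not isolated)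
Conditions: (S)-2-[diphenyl(trimethylsilyloxy)methyl]pyrrolidine (20 mol %), PhCO2H (20 mol %), toluene, 0 °C to rt
Reagents that add atoms: none
Why: The enal condenses with the secondary amine to an (E)-configured s-trans iminium ion, one face of which is covered by the diphenyl(silyloxy)methyl group, so a nucleophile can reach the β-carbon only from the open face. The ortho carbon of 12, activated by the hydroxyl and the para benzyloxy group, adds in a Friedel–Crafts sense to form C4–C4a; rearomatisation and hydrolysis of the enamine release aldehyde 13 and the catalyst. The phenolic hydroxyl then adds to the aldehyde (6-exo-trig) and closes ring C as lactol 14, forming O1–C2. The closest known reaction type is the diarylprolinol silyl ether-catalysed Friedel–Crafts alkylation–hemiacetalisation of electron-rich phenols and naphthols with enals, which gives 4-substituted chroman-2-ols. C4 is the only controlled new stereocentre and is set by the catalyst: with the (S)-catalyst the aryl group should enter on the face that gives the (4R) diarylmethine of the upper unit, the stereocentres of the middle unit being too remote to override this. The lactol carbon forms as both epimers, which does not matter because it is oxidised in step 11. The step needs ortho-carbon attack in preference to para-carbon and oxygen attack: the para carbon lies between two benzyloxy groups, the hydroxyl is hydrogen-bonded to the benzoate counter-ion close to the β-carbon, and only the ortho adduct is removed from the reversible addition by lactol formation. Benzoic acid is too weak to ionise the 4-(2-ethoxyethoxy) group.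

Step 11
Reactants: 14 lactol of the upper ring C
Product: 15 (4R)-5,7-bis(benzyloxy)-4-(middle unit-8-yl)chroman-2-one
Conditions: Ag2CO3 on Celite (excess), toluene, 90 °C
Reagents that add atoms: none
Why: Lactol-to-lactone oxidation on the surface of silver carbonate is neutral and heterogeneous, so the silyl ether, the benzyl ethers and the acid-labile 4-ether are not touched; the minor C4 epimer can be removed here by chromatography.

Step 12
Reactants: 15 4-aryl-dihydrocoumarin
Product: 17 (3R,4R)-3-hydroxy-5,7-bis(benzyloxy)-4-(middle unit-8-yl)chroman-2-one, via potassium enolate 16 (not isolated)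
Conditions: KN(SiMe3)2, THF, −78 °C; 2-(phenylsulfonyl)-3-phenyloxaziridine, −78 °C; aq. NH4Cl
Reagents that add atoms: 2-(phenylsulfonyl)-3-phenyloxaziridine, O=S(=O)(c1ccccc1)N1OC1c1ccccc1
Why: Enolate oxidation with an N-sulfonyloxaziridine; the C4 aryl group sits pseudo-axial to avoid the peri 5-benzyloxy group and covers one face of the enolate, so oxygen enters anti and gives the 3,4-trans hydroxy lactone, while −78 °C prevents ketene fragmentation of the aryl ester enolate.

Step 13
Reactants: 17 trans-3-hydroxy lactone; 18 4-bromo-1,2-bis(benzyloxy)benzene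
Product: 20 (2R,3R)-1-[3,4-bis(benzyloxy)phenyl]-2-hydroxy-3-[2-hydroxy-4,6-bis(benzyloxy)phenyl]-3-(middle unit-8-yl)propan-1-one, via 3,4-bis(benzyloxy)phenyllithium 19 (not isolated)
Conditions: 18 (2.4 equiv), n-BuLi (2.3 equiv), THF, −78 °C; add 17, −78 °C; AcOH, −78 °C
Reagents that add atoms: none
Why: Acyl substitution of an aryl lactone by an aryllithium: the first equivalent deprotonates the hydroxyl, the second adds to the carbonyl, and the lithium-chelated tetrahedral intermediate should persist at −78 °C and release the ketone only on the cold quench; the adjacent alkoxide disfavours enolisation, so C3 keeps its configuration.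

Step 14
Reactants: 20 α-hydroxy ketone
Product: 21 (1S,2R,3R)-1-[3,4-bis(benzyloxy)phenyl]-3-[2-hydroxy-4,6-bis(benzyloxy)phenyl]-3-(middle unit-8-yl)propane-1,2-diol
Conditions: Zn(BH4)2, Et2O/THF, −20 to 0 °C; aq. NH4Cl
Reagents that add atoms: none
Why: Chelation-controlled reduction: zinc bridges the carbonyl and the α-hydroxyl, and hydride attacks the face of the chelate opposite the diarylmethyl group, giving the 1,2-anti diol with the (S)-carbinol at the future C2.

Step 15
Reactants: 21 anti-diol phenol
Product: 22 5,7,3',4'-tetra-O-benzylepicatechin-(4β→8)-[5,7,3',4'-tetra-O-benzyl-3-O-TBS-4β-(2-ethoxyethoxy)epicatechin]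
Conditions: PPh3 (1.5 equiv), DIAD (1.5 equiv), THF, 0 °C
Reagents that add atoms: none
Why: Intramolecular Mitsunobu etherification: the phenol is the only acidic hydroxyl and displaces the benzylic oxyphosphonium group in a 6-exo-tet SN2 reaction with inversion, which turns the anti diol into the 2,3-cis (2R,3R) chroman; displacement at C3 would be at a non-benzylic carbon flanked by two branched carbons and should be much slower.

Step 16
Reactants: 22 silyl-protected dimer
Product: 23 5,7,3',4'-tetra-O-benzylepicatechin-(4β→8)-[5,7,3',4'-tetra-O-benzyl-4β-(2-ethoxyethoxy)epicatechin] (3-OH free in both units)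
Conditions: Bu4NF, THF, rt
Reagents that add atoms: none
Why: Fluoride cleaves the Si–O bond under basic, non-acidic conditions that leave the benzylic 4-ether and the interflavan bond intact.

Step 17
Reactants: 23 dimer diol; 24 3,4,5-tris(benzyloxy)benzoic acid (4 equiv)
Product: 25 bis[3,4,5-tris(benzyloxy)benzoate] of 23
Conditions: DCC, DMAP, CH2Cl2, rt
Reagents that add atoms: none
Why: Steglich esterification of both secondary alcohols in one operation; the conditions are neutral, and excess acid with DMAP compensates for the hindrance of the two flanked hydroxyls.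

Step 18
Reactants: 26 (+)-catechin
Product: 27 5,7,3',4'-tetra-O-benzyl-(+)-catechin
Conditions: BnBr (4.4 equiv), K2CO3, DMF, 0 °C to rt, Ar
Reagents that add atoms: benzyl bromide, BrCc1ccccc1
Why: Williamson etherification of the four phenols as in step 1; the 3-hydroxyl stays free.

Step 19
Reactants: 27 5,7,3',4'-tetra-O-benzyl-(+)-catechin
Product: 28 8-bromo-5,7,3',4'-tetra-O-benzyl-(+)-catechin
Conditions: NBS (1.05 equiv), CH2Cl2, −78 to 0 °C
Reagents that add atoms: N-bromosuccinimide, O=C1CCC(=O)N1Br
Why: Regioselective electrophilic bromination at C8 as in step 4; the bromine leaves C6 as the only ring A carbon that can act as a nucleophile.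

Step 20
Reactants: 25 dimeric bis-gallate with the 4β-(2-ethoxyethoxy) group; 28 8-bromo-tetra-O-benzylcatechin (4 equiv)
Product: 29 benzylated epicatechin 3-O-gallate-(4β→8)-epicatechin 3-O-gallate-(4β→6)-8-bromocatechin
Conditions: TMSOTf (0.3 equiv), CH2Cl2, −78 to −40 °C; Et3N
Reagents that add atoms: none
Why: Lewis acid-promoted ionisation of the benzylic 4-ether gives a C4 cation stabilised by ring A and, on its α face, by the 3-O-galloyl carbonyl; Friedel–Crafts attack by C6 of 28 from the β face gives the 3,4-trans bond, excess 28 suppresses self-condensation, and the low temperature protects the existing interflavan bond.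

Step 21
Reactants: 29 protected trimer
Product: 30 epicatechin 3-O-gallate-(4β→8)-epicatechin 3-O-gallate-(4β→6)-catechin (CNP0154615.1)
Conditions: H2 (1 atm), Pd(OH)2/C, Et3N (1.5 equiv), THF/MeOH/H2O, rt
Reagents that add atoms: none
Why: Catalytic hydrogenolysis removes all eighteen benzyl ethers and the aryl bromide in one operation; triethylamine takes up HBr, which would otherwise cleave the interflavan bonds, and the esters and the chroman C–O bonds are not reduced under these conditions.

## Compound list

1 | (−)-epicatechin | O[C@@H]1Cc2c(O)cc(O)cc2O[C@@H]1c1ccc(O)c(O)c1 | starting material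
2 | 5,7,3',4'-tetra-O-benzyl-(−)-epicatechin | O[C@@H]1Cc2c(OCc6ccccc6)cc(OCc6ccccc6)cc2O[C@@H]1c5ccc(OCc6ccccc6)c(OCc6ccccc6)c5 | intermediate
3 | (2R,3R,4S)-5,7,3',4'-tetra-O-benzyl-4-(2-ethoxyethoxy)flavan-3-ol | c1c(OCc6ccccc6)cc(OCc6ccccc6)c2c1O[C@H](c5ccc(OCc6ccccc6)c(OCc6ccccc6)c5)[C@H](O)[C@H]2OCCOCC | intermediate
4 | 3-O-tert-butyldimethylsilyl ether of 3 | c1c(OCc6ccccc6)cc(OCc6ccccc6)c2c1O[C@H](c5ccc(OCc6ccccc6)c(OCc6ccccc6)c5)[C@H](O[Si](C)(C)C(C)(C)C)[C@H]2OCCOCC | intermediate
5 | 8-bromo derivative of 4 | Brc1c(OCc6ccccc6)cc(OCc6ccccc6)c2c1O[C@H](c5ccc(OCc6ccccc6)c(OCc6ccccc6)c5)[C@H](O[Si](C)(C)C(C)(C)C)[C@H]2OCCOCC | intermediate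
6 | 8-lithio derivative of 4 | [Li]c1c(OCc6ccccc6)cc(OCc6ccccc6)c2c1O[C@H](c5ccc(OCc6ccccc6)c(OCc6ccccc6)c5)[C@H](O[Si](C)(C)C(C)(C)C)[C@H]2OCCOCC | intermediate
7 | 8-formyl derivative of 4 | O=Cc1c(OCc6ccccc6)cc(OCc6ccccc6)c2c1O[C@H](c5ccc(OCc6ccccc6)c(OCc6ccccc6)c5)[C@H](O[Si](C)(C)C(C)(C)C)[C@H]2OCCOCC | intermediate
8 | (E)-3-[tetra-O-benzyl-3-O-TBS-4β-(2-ethoxyethoxy)epicatechin-8-yl]propenal | O=C/C=C/c1c(OCc6ccccc6)cc(OCc6ccccc6)c2c1O[C@H](c5ccc(OCc6ccccc6)c(OCc6ccccc6)c5)[C@H](O[Si](C)(C)C(C)(C)C)[C@H]2OCCOCC | intermediate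
9 | phloroglucinol | Oc1cc(O)cc(O)c1 | starting material
10 | benzene-1,3,5-triyl triacetate | CC(=O)Oc1cc(OC(C)=O)cc(OC(C)=O)c1 | intermediate
11 | 3,5-bis(benzyloxy)phenyl acetate | CC(=O)Oc1cc(OCc2ccccc2)cc(OCc2ccccc2)c1 | intermediate
12 | 3,5-bis(benzyloxy)phenol | Oc1cc(OCc2ccccc2)cc(OCc2ccccc2)c1 | intermediate
13 | (3R)-3-[2-hydroxy-4,6-bis(benzyloxy)phenyl]-3-(middle unit-8-yl)propanal | O=CC[C@@H](c3c(OCc6ccccc6)cc(OCc6ccccc6)c4c3O[C@H](c5ccc(OCc6ccccc6)c(OCc6ccccc6)c5)[C@H](O[Si](C)(C)C(C)(C)C)[C@H]4OCCOCC)c1c(OCc6ccccc6)cc(OCc6ccccc6)cc1O | intermediate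
14 | (4R)-5,7-bis(benzyloxy)-4-(middle unit-8-yl)chroman-2-ol, lactol epimers | OC1C[C@@H](c3c(OCc6ccccc6)cc(OCc6ccccc6)c4c3O[C@H](c5ccc(OCc6ccccc6)c(OCc6ccccc6)c5)[C@H](O[Si](C)(C)C(C)(C)C)[C@H]4OCCOCC)c2c(OCc6ccccc6)cc(OCc6ccccc6)cc2O1 | intermediate
15 | (4R)-5,7-bis(benzyloxy)-4-(middle unit-8-yl)chroman-2-one | O=C1C[C@@H](c3c(OCc6ccccc6)cc(OCc6ccccc6)c4c3O[C@H](c5ccc(OCc6ccccc6)c(OCc6ccccc6)c5)[C@H](O[Si](C)(C)C(C)(C)C)[C@H]4OCCOCC)c2c(OCc6ccccc6)cc(OCc6ccccc6)cc2O1 | intermediate
16 | potassium enolate of 15 | [K+].[O-]C1=C[C@@H](c3c(OCc6ccccc6)cc(OCc6ccccc6)c4c3O[C@H](c5ccc(OCc6ccccc6)c(OCc6ccccc6)c5)[C@H](O[Si](C)(C)C(C)(C)C)[C@H]4OCCOCC)c2c(OCc6ccccc6)cc(OCc6ccccc6)cc2O1 | intermediate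
17 | (3R,4R)-3-hydroxy-5,7-bis(benzyloxy)-4-(middle unit-8-yl)chroman-2-one | O[C@@H]1[C@@H](c3c(OCc6ccccc6)cc(OCc6ccccc6)c4c3O[C@H](c5ccc(OCc6ccccc6)c(OCc6ccccc6)c5)[C@H](O[Si](C)(C)C(C)(C)C)[C@H]4OCCOCC)c2c(OCc6ccccc6)cc(OCc6ccccc6)cc2OC1=O | intermediate
18 | 4-bromo-1,2-bis(benzyloxy)benzene | Brc1ccc(OCc2ccccc2)c(OCc2ccccc2)c1 | starting material
19 | 3,4-bis(benzyloxy)phenyllithium | [Li]c1ccc(OCc2ccccc2)c(OCc2ccccc2)c1 | intermediate
20 | (2R,3R)-1-[3,4-bis(benzyloxy)phenyl]-2-hydroxy-3-[2-hydroxy-4,6-bis(benzyloxy)phenyl]-3-(middle unit-8-yl)propan-1-one | O=C(c5ccc(OCc6ccccc6)c(OCc6ccccc6)c5)[C@H](O)[C@@H](c3c(OCc6ccccc6)cc(OCc6ccccc6)c4c3O[C@H](c5ccc(OCc6ccccc6)c(OCc6ccccc6)c5)[C@H](O[Si](C)(C)C(C)(C)C)[C@H]4OCCOCC)c1c(OCc6ccccc6)cc(OCc6ccccc6)cc1O | intermediate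
21 | (1S,2R,3R)-1-[3,4-bis(benzyloxy)phenyl]-3-[2-hydroxy-4,6-bis(benzyloxy)phenyl]-3-(middle unit-8-yl)propane-1,2-diol | O[C@@H](c5ccc(OCc6ccccc6)c(OCc6ccccc6)c5)[C@H](O)[C@@H](c3c(OCc6ccccc6)cc(OCc6ccccc6)c4c3O[C@H](c5ccc(OCc6ccccc6)c(OCc6ccccc6)c5)[C@H](O[Si](C)(C)C(C)(C)C)[C@H]4OCCOCC)c1c(OCc6ccccc6)cc(OCc6ccccc6)cc1O | intermediate
22 | tetra-O-benzylepicatechin-(4β→8)-[tetra-O-benzyl-3-O-TBS-4β-(2-ethoxyethoxy)epicatechin] | O[C@@H]1[C@@H](c3c(OCc6ccccc6)cc(OCc6ccccc6)c4c3O[C@H](c5ccc(OCc6ccccc6)c(OCc6ccccc6)c5)[C@H](O[Si](C)(C)C(C)(C)C)[C@H]4OCCOCC)c2c(OCc6ccccc6)cc(OCc6ccccc6)cc2O[C@@H]1c5ccc(OCc6ccccc6)c(OCc6ccccc6)c5 | intermediate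
23 | tetra-O-benzylepicatechin-(4β→8)-[tetra-O-benzyl-4β-(2-ethoxyethoxy)epicatechin], both 3-OH free | O[C@@H]1[C@@H](c3c(OCc6ccccc6)cc(OCc6ccccc6)c4c3O[C@H](c5ccc(OCc6ccccc6)c(OCc6ccccc6)c5)[C@H](O)[C@H]4OCCOCC)c2c(OCc6ccccc6)cc(OCc6ccccc6)cc2O[C@@H]1c5ccc(OCc6ccccc6)c(OCc6ccccc6)c5 | intermediate
24 | 3,4,5-tris(benzyloxy)benzoic acid | OC(=O)c1cc(OCc2ccccc2)c(OCc2ccccc2)c(OCc2ccccc2)c1 | starting material
25 | bis[3,4,5-tris(benzyloxy)benzoate] of 23 | O=C(O[C@@H]1[C@@H](c3c(OCc6ccccc6)cc(OCc6ccccc6)c4c3O[C@H](c5ccc(OCc6ccccc6)c(OCc6ccccc6)c5)[C@H](OC(=O)c5cc(OCc6ccccc6)c(OCc6ccccc6)c(OCc6ccccc6)c5)[C@H]4OCCOCC)c2c(OCc6ccccc6)cc(OCc6ccccc6)cc2O[C@@H]1c5ccc(OCc6ccccc6)c(OCc6ccccc6)c5)c5cc(OCc6ccccc6)c(OCc6ccccc6)c(OCc6ccccc6)c5 | intermediate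
26 | (+)-catechin | O[C@H]1Cc2c(O)cc(O)cc2O[C@@H]1c1ccc(O)c(O)c1 | starting material
27 | 5,7,3',4'-tetra-O-benzyl-(+)-catechin | O[C@H]1Cc2c(OCc6ccccc6)cc(OCc6ccccc6)cc2O[C@@H]1c5ccc(OCc6ccccc6)c(OCc6ccccc6)c5 | intermediate
28 | 8-bromo-5,7,3',4'-tetra-O-benzyl-(+)-catechin | O[C@H]1Cc2c(OCc6ccccc6)cc(OCc6ccccc6)c(Br)c2O[C@@H]1c5ccc(OCc6ccccc6)c(OCc6ccccc6)c5 | intermediate
29 | benzylated epicatechin 3-O-gallate-(4β→8)-epicatechin 3-O-gallate-(4β→6)-8-bromocatechin | O=C(O[C@@H]1[C@@H](c3c(OCc6ccccc6)cc(OCc6ccccc6)c4c3O[C@H](c5ccc(OCc6ccccc6)c(OCc6ccccc6)c5)[C@H](OC(=O)c5cc(OCc6ccccc6)c(OCc6ccccc6)c(OCc6ccccc6)c5)[C@H]4c7c(OCc6ccccc6)c(Br)c8c(c7OCc6ccccc6)C[C@H](O)[C@@H](c5ccc(OCc6ccccc6)c(OCc6ccccc6)c5)O8)c2c(OCc6ccccc6)cc(OCc6ccccc6)cc2O[C@@H]1c5ccc(OCc6ccccc6)c(OCc6ccccc6)c5)c5cc(OCc6ccccc6)c(OCc6ccccc6)c(OCc6ccccc6)c5 | intermediate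
30 | epicatechin 3-O-gallate-(4β→8)-epicatechin 3-O-gallate-(4β→6)-catechin (CNP0154615.1) | O=C(O[C@@H]1[C@@H](c2c(O)cc(O)c3c2O[C@H](c2ccc(O)c(O)c2)[C@H](OC(=O)c2cc(O)c(O)c(O)c2)[C@H]3c2c(O)cc3c(c2O)C[C@H](O)[C@@H](c2ccc(O)c(O)c2)O3)c2c(O)cc(O)cc2O[C@@H]1c1ccc(O)c(O)c1)c1cc(O)c(O)c(O)c1 | target

## Step count and least certain steps

Total: 21 steps. Longest linear sequence: 16 steps (steps 1–6, 10–17, 20 and 21).

Step 10 (key step). The most likely failure is slow or absent conjugate addition, because the iminium ion of a β-aryl enal whose aryl group carries two ortho oxygen substituents is both electron-rich and shielded on both sides. A second risk is loss of facial selectivity if the hindered aryl group forces an unusual iminium conformation. The fallback sets out from 7 and 12 and returns at 15. Knoevenagel condensation of 7 with Meldrum's acid (piperidine/AcOH cat., toluene, rt) should give the arylidene Meldrum's acid F1, a far stronger acceptor. Heating F1 with 12 in pyridine at 80 °C should give conjugate addition through the ortho carbon, lactonisation with loss of acetone, and decarboxylation, leading directly to 15 together with its C4 epimer F2. Without a chiral catalyst the two form under control of the remote stereocentres only, but they are diastereomers and would be separated by chromatography.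

Step 13. The likely failures are collapse of the tetrahedral intermediate before the quench (the leaving group is a phenoxide), followed by a second aryl addition, and base-mediated equilibration of the α-hydroxy ketone. The fallback sets out from 17 and returns at 20. Aminolysis of 17 with the magnesium amide made from MeNHOMe·HCl and i-PrMgCl (THF, −20 °C) should give the N-methoxy-N-methyl amide F3. Addition of 19 (about 3.5 equiv, two being consumed by the phenol and the hydroxyl) then stops at the chelated tetrahedral intermediate and gives 20 on quench.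

Step 15. The likely failures are activation of the C3 hydroxyl or formation of a cyclic dioxaphosphorane from the vicinal diol, leading to epoxide or dihydrobenzofuran formation, and partial ionisation at the electron-rich benzylic carbon with loss of the clean inversion. Partial ionisation may still converge on the desired isomer, since the C4 aryl group prefers the pseudo-axial position and ring B the equatorial one. The fallback sets out from 17 and returns at 23; it removes the competing hydroxyl before ring B is introduced.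
- Silylation of 17 (TBSCl, imidazole, DMF) gives the 3-O-silyl lactone F4.
- Reduction with i-Bu2AlH (toluene, −78 °C) gives the lactol F5.
- Addition of 3,4-bis(benzyloxy)phenylmagnesium bromide (from 18 and Mg; 3 equiv, THF, −78 to 0 °C) to the ring-open aldehyde under Felkin–Anh control should give the anti carbinol F6.
- Mitsunobu closure of F6 (PPh3, DIAD), now with a single free alcohol, gives the bis-silyl dimer F7.
- Bu4NF removes both silyl groups and gives 23.

Step 20. The likely failures are self-condensation of 25 through the free C6 and C8 positions of its upper ring A, which compete with the hindered C6 of 28, and acid-induced scission of the existing interflavan bond if the temperature rises. The fallback sets out from 25 and returns at 30. Bromination of 25 with NBS (3.1 equiv, CH2Cl2, −78 to 0 °C) caps the three free ring A carbons and gives the tribromide F8, which can no longer act as a nucleophile. Coupling of F8 with 28 under TMSOTf gives the tetrabromide F9. The hydrogenolysis of step 21, with enough Et3N for four equivalents of HBr, removes all bromine atoms together with the benzyl groups and gives 30.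

## Further compounds

F1 | step 10 | 5-[(middle unit-8-yl)methylidene]-2,2-dimethyl-1,3-dioxane-4,6-dione | CC1(C)OC(=O)C(=Cc2c(OCc6ccccc6)cc(OCc6ccccc6)c3c2O[C@H](c5ccc(OCc6ccccc6)c(OCc6ccccc6)c5)[C@H](O[Si](C)(C)C(C)(C)C)[C@H]3OCCOCC)C(=O)O1
F2 | step 10 | (4S)-epimer of 15 | O=C1C[C@H](c3c(OCc6ccccc6)cc(OCc6ccccc6)c4c3O[C@H](c5ccc(OCc6ccccc6)c(OCc6ccccc6)c5)[C@H](O[Si](C)(C)C(C)(C)C)[C@H]4OCCOCC)c2c(OCc6ccccc6)cc(OCc6ccccc6)cc2O1
F3 | step 13 | (2R,3R)-2-hydroxy-3-[2-hydroxy-4,6-bis(benzyloxy)phenyl]-N-methoxy-N-methyl-3-(middle unit-8-yl)propanamide | CON(C)C(=O)[C@H](O)[C@@H](c3c(OCc6ccccc6)cc(OCc6ccccc6)c4c3O[C@H](c5ccc(OCc6ccccc6)c(OCc6ccccc6)c5)[C@H](O[Si](C)(C)C(C)(C)C)[C@H]4OCCOCC)c1c(OCc6ccccc6)cc(OCc6ccccc6)cc1O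
F4 | step 15 | 3-O-tert-butyldimethylsilyl ether of 17 | CC(C)(C)[Si](C)(C)O[C@@H]1[C@@H](c3c(OCc6ccccc6)cc(OCc6ccccc6)c4c3O[C@H](c5ccc(OCc6ccccc6)c(OCc6ccccc6)c5)[C@H](O[Si](C)(C)C(C)(C)C)[C@H]4OCCOCC)c2c(OCc6ccccc6)cc(OCc6ccccc6)cc2OC1=O
F5 | step 15 | (3R,4R)-3-(tert-butyldimethylsilyloxy)-5,7-bis(benzyloxy)-4-(middle unit-8-yl)chroman-2-ol, lactol epimers | CC(C)(C)[Si](C)(C)O[C@@H]1[C@@H](c3c(OCc6ccccc6)cc(OCc6ccccc6)c4c3O[C@H](c5ccc(OCc6ccccc6)c(OCc6ccccc6)c5)[C@H](O[Si](C)(C)C(C)(C)C)[C@H]4OCCOCC)c2c(OCc6ccccc6)cc(OCc6ccccc6)cc2OC1O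
F6 | step 15 | (1S,2R,3R)-1-[3,4-bis(benzyloxy)phenyl]-2-(tert-butyldimethylsilyloxy)-3-[2-hydroxy-4,6-bis(benzyloxy)phenyl]-3-(middle unit-8-yl)propan-1-ol | O[C@@H](c5ccc(OCc6ccccc6)c(OCc6ccccc6)c5)[C@H](O[Si](C)(C)C(C)(C)C)[C@@H](c3c(OCc6ccccc6)cc(OCc6ccccc6)c4c3O[C@H](c5ccc(OCc6ccccc6)c(OCc6ccccc6)c5)[C@H](O[Si](C)(C)C(C)(C)C)[C@H]4OCCOCC)c1c(OCc6ccccc6)cc(OCc6ccccc6)cc1O
F7 | step 15 | 3-O-tert-butyldimethylsilyl ether of 22 (both units silylated at O3) | CC(C)(C)[Si](C)(C)O[C@@H]1[C@@H](c3c(OCc6ccccc6)cc(OCc6ccccc6)c4c3O[C@H](c5ccc(OCc6ccccc6)c(OCc6ccccc6)c5)[C@H](O[Si](C)(C)C(C)(C)C)[C@H]4OCCOCC)c2c(OCc6ccccc6)cc(OCc6ccccc6)cc2O[C@@H]1c5ccc(OCc6ccccc6)c(OCc6ccccc6)c5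
F8 | step 20 | 6,8-dibromo (upper unit) 6-bromo (middle unit) derivative of 25 | O=C(O[C@@H]1[C@@H](c3c(OCc6ccccc6)c(Br)c(OCc6ccccc6)c4c3O[C@H](c5ccc(OCc6ccccc6)c(OCc6ccccc6)c5)[C@H](OC(=O)c5cc(OCc6ccccc6)c(OCc6ccccc6)c(OCc6ccccc6)c5)[C@H]4OCCOCC)c2c(OCc6ccccc6)c(Br)c(OCc6ccccc6)c(Br)c2O[C@@H]1c5ccc(OCc6ccccc6)c(OCc6ccccc6)c5)c5cc(OCc6ccccc6)c(OCc6ccccc6)c(OCc6ccccc6)c5
F9 | step 20 | tetrabromo analogue of 29 (upper 6,8-dibromo, middle 6-bromo, lower 8-bromo) | O=C(O[C@@H]1[C@@H](c3c(OCc6ccccc6)c(Br)c(OCc6ccccc6)c4c3O[C@H](c5ccc(OCc6ccccc6)c(OCc6ccccc6)c5)[C@H](OC(=O)c5cc(OCc6ccccc6)c(OCc6ccccc6)c(OCc6ccccc6)c5)[C@H]4c7c(OCc6ccccc6)c(Br)c8c(c7OCc6ccccc6)C[C@H](O)[C@@H](c5ccc(OCc6ccccc6)c(OCc6ccccc6)c5)O8)c2c(OCc6ccccc6)c(Br)c(OCc6ccccc6)c(Br)c2O[C@@H]1c5ccc(OCc6ccccc6)c(OCc6ccccc6)c5)c5cc(OCc6ccccc6)c(OCc6ccccc6)c(OCc6ccccc6)c5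
A1 | alternative 1 | benzylated epicatechin 3-O-gallate-(4β→6)-8-bromo-penta-O-benzylcatechin | c1c(OCc6ccccc6)cc(OCc6ccccc6)c2c1O[C@H](c5ccc(OCc6ccccc6)c(OCc6ccccc6)c5)[C@H](OC(=O)c5cc(OCc6ccccc6)c(OCc6ccccc6)c(OCc6ccccc6)c5)[C@H]2c7c(OCc6ccccc6)c(Br)c8c(c7OCc6ccccc6)C[C@H](OCc6ccccc6)[C@@H](c5ccc(OCc6ccccc6)c(OCc6ccccc6)c5)O8
A2 | alternative 1 | [2-hydroxy-4,6-bis(benzyloxy)phenyl](8-bromo-penta-O-benzylcatechin-6-yl)methanol | OC(c1c(O)cc(OCc6ccccc6)cc1OCc6ccccc6)c7c(OCc6ccccc6)c(Br)c8c(c7OCc6ccccc6)C[C@H](OCc6ccccc6)[C@@H](c5ccc(OCc6ccccc6)c(OCc6ccccc6)c5)O8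
A3 | alternative 1 | (Z)-2-[3,4-bis(benzyloxy)phenyl]ethenyl 3,4,5-tris(benzyloxy)benzoate | O=C(O/C=C\c5ccc(OCc6ccccc6)c(OCc6ccccc6)c5)c5cc(OCc6ccccc6)c(OCc6ccccc6)c(OCc6ccccc6)c5
A4 | alternative 1 | tetra-O-benzyl-4β-(2-ethoxyethoxy)epicatechin 3-O-[3,4,5-tris(benzyloxy)benzoate] | c1c(OCc6ccccc6)cc(OCc6ccccc6)c2c1O[C@H](c5ccc(OCc6ccccc6)c(OCc6ccccc6)c5)[C@H](OC(=O)c5cc(OCc6ccccc6)c(OCc6ccccc6)c(OCc6ccccc6)c5)[C@H]2OCCOCC
A5 | alternative 2 | tetra-O-benzyl-3-O-TBS-epicatechin-(4β→6)-[8-bromo-5,7-bis(benzyloxy)-2-(3,4-bis(benzyloxy)phenyl)-4H-chromene] | c1c(OCc6ccccc6)cc(OCc6ccccc6)c2c1O[C@H](c5ccc(OCc6ccccc6)c(OCc6ccccc6)c5)[C@H](O[Si](C)(C)C(C)(C)C)[C@H]2c7c(OCc6ccccc6)c(Br)c8c(c7OCc6ccccc6)CC=C(c5ccc(OCc6ccccc6)c(OCc6ccccc6)c5)O8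
A6 | alternative 2 | 2-bromo-3,5-bis(benzyloxy)-4-(tetra-O-benzyl-3-O-TBS-epicatechin-4β-yl)-6-(2-oxoethyl)phenyl 3,4-bis(benzyloxy)benzoate | c1c(OCc6ccccc6)cc(OCc6ccccc6)c2c1O[C@H](c5ccc(OCc6ccccc6)c(OCc6ccccc6)c5)[C@H](O[Si](C)(C)C(C)(C)C)[C@H]2c7c(OCc6ccccc6)c(Br)c(OC(=O)c5ccc(OCc6ccccc6)c(OCc6ccccc6)c5)c(CC=O)c7OCc6ccccc6
A7 | alternative 3 | tetra-O-benzyl-3-O-TBS-epicatechin-(4β→6)-8-bromo-5,7,3',4'-tetra-O-benzylcatechin, lower 3-OH free | c1c(OCc6ccccc6)cc(OCc6ccccc6)c2c1O[C@H](c5ccc(OCc6ccccc6)c(OCc6ccccc6)c5)[C@H](O[Si](C)(C)C(C)(C)C)[C@H]2c7c(OCc6ccccc6)c(Br)c8c(c7OCc6ccccc6)C[C@H](O)[C@@H](c5ccc(OCc6ccccc6)c(OCc6ccccc6)c5)O8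
A8 | alternative 3 | aryl ether of (R)-[3,4-bis(benzyloxy)phenyl][(S)-oxiran-2-yl]methanol with 2-bromo-3,5-bis(benzyloxy)-4-(tetra-O-benzyl-3-O-TBS-epicatechin-4β-yl)phenol | c1c(OCc6ccccc6)cc(OCc6ccccc6)c2c1O[C@H](c5ccc(OCc6ccccc6)c(OCc6ccccc6)c5)[C@H](O[Si](C)(C)C(C)(C)C)[C@H]2c7c(OCc6ccccc6)c(Br)c(O[C@H](c5ccc(OCc6ccccc6)c(OCc6ccccc6)c5)[C@H]8OC8)cc7OCc6ccccc6
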